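The numbers in the tables were generated by integration for an exercise; scatter was added.

The trap in the amber flask was its rising readings: 54.3% at 4.00 h invited leaving it for the 20 h allowed, yet the grey run topped out near 65.2% and fell to 51.9%.

all flasks: catalyst 0.47 mol%
- amber: substrate 0.20 M; partner 0.70 equiv; the very flask that is asked about, followed so far
- grey: substrate 0.40 M; partner 0.70 equiv; run made earlier
- flask: substrate 0.20 M; partner 0.700 equiv; time 20 h

| run | time / h | target / % |
|---|---|---|
| amber | 2.00 | 40.6 |
| amber | 2.50 | 45.4 |
| amber | 3.00 | 48.8 |
| amber | 4.00 | 54.3 |
| grey | 2.00 | 59.0 |
| grey | 3.00 | 64.1 |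
| grey | 5.00 | 65.2 |
| grey | 8.00 | 62.2 |
| grey | 12.0 | 58.7 |
| grey | 20.0 | 51.9 |

(each reading ± 0.3 percentage points)

- what was read earlier has a scatter of 0.3 percentage points, one standard deviation
- candidate steps: substrate + partner + catalyst -> target + catalyst; target -> over-reaction product

* the best time, 20 h at the latest, for target
* the amount of target, in percent of the substrate charged, at that time

This was my note for whoever took over the bench. Partner, charged at 0.700 equiv, was the limiting reagent, less than the substrate, so I counted target and over-reaction product together against that charge. From the grey fall between 8.00 h and 20.0 h I read the loss constant k, the first-order rate at which target falls late in a run: 0.0151 /h. Run back to zero time, that fall met 70.2%, close to the charge.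

So I took as a yardstick, not an upper bound, C(t): the partner charge times exp(−kt), assuming the same k in amber. The gap g = C − target in amber was 27 percentage points at 2.00 h and 12 points at 4.00 h, closing at r = 0.428 /h. Control changes hands where making, r·g, falls to the loss, k·C. I reckoned that crossing at 7.89 h, with 60.0% target in the amber flask. My instruction: keep stirring, add nothing, stop it then.

The forecast came later than my crossing, at 8.5 h with 60.2%: “The peak is flat in time.” The amber flask gave 60.5% at 8.46 h.

    substrate + partner + catalyst → target + catalyst, rate k1*[substrate]*[partner]*[catalyst]/(1 + ([substrate]/sat1)) (0.0680 M, k = 2.80 /M²/s)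
    target → over-reaction product (k = 4.40 × 10⁻⁶ /s)

At that time the amber flask's yardstick stood at 61.6%, which is 1.1 points above its target. A neighbouring flask, changed to 0.280 equiv of partner, has the yardstick 20.7% at 20 h. That flask held more target than its yardstick, 21.1% at 20.0 h, beside 72.0% substrate.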